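Late in both earlier runs the product climbs ever more slowly, so the question is what the climb is heading for.

common to all: starting material 0.10 M

|  | coupling partner | free catalyst | remark | time |
|---|---|---|---|---|
| winter | 0.50 M | 2.4 mM | run made earlier |  |
| dusk | 0.50 M | 9.4 mM | run made earlier |  |
| flask | 0.500 M | 4.7 mM |  | 10 h |

| run | time / h | product / % | catalyst intermediate D / % | starting material / % |
|---|---|---|---|---|
| winter | 0.500 | 3.5 | 0.1 | 95.1 |
| winter | 0.833 | 5.6 | 0 | 94.2 |
| winter | 1.33 | 7.7 | 0.4 | 91.7 |
| winter | 2.00 | 11.1 | 0.5 | 87.1 |
| winter | 4.00 | 20.8 | 0.6 | 79.2 |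
| winter | 6.00 | 27.2 | 1.3 | 72.6 |
| dusk | 0.417 | 7.5 | 0.8 | 87.0 |
| dusk | 1.33 | 25.3 | 3.9 | 69.2 |
| dusk | 2.00 | 35.7 | 2.8 | 58.4 |
| dusk | 3.00 | 46.7 | 2.7 | 46.8 |
| dusk | 5.00 | 62.9 | 3.8 | 30.6 |
| dusk | 6.00 | 67.6 | 5.0 | 24.4 |

(each reading ± 0.5 percentage points)

- the product standing at 10 h, as a percentage of the starting material charged
- the catalyst intermediate D standing at 10 h, as a percentage of the starting material charged
- amount of product if the flask were left three thousand times as long, in percent of the starting material charged

- the numbers in the tables scatter by 0.5 percentage points (one standard deviation)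

Take the catalyst first. By hand, product would follow the charge, and dusk holds 3.92 times the catalyst of winter. Yet at 6.00 h dusk reads 67.6 % against 27.2 %, a factor of 2.49.

Then time. By hand, a steady rate would repeat winter's first 2.00 h, worth 11.1 %, but the last span of that length brings 6.4 percentage points. That rate has fallen further than the starting material, which still reads 72.6 %, so something else is running down with time.

Comparing equal early and late spans gives the fade rate, the first-order constant at which the product's rate falls: 0.138 h⁻¹ in winter and 0.268 h⁻¹ in dusk. The new flask's catalyst lies at the geometric middle of the two, so we take the geometric mean, 0.192 h⁻¹, a half-life of 3.61 h. A first-order fade implies a plateau: we read winter's as 46.1 % and dusk's as 84.5 %, so our estimate for the new flask, their geometric middle, is 62.4 %. By 10 h we expect the new flask to reach a share 85.4 % of that plateau, so we reckon on 53.3 % product. If the fading thing is the coupling partner, 14.7 % of its charge remains then. For catalyst intermediate D we offer no reckoning.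

The forecast gives 58 % (53 % to 62 %) of product, 2.6 % (1.8 % to 3.6 %) of D and 78 % (68 % to 96 %) for the long wait, reading “time-based catalyst loss rather than product inhibition”. Our plateau lies below its range.

At 10 h the flask gives 54.4 % of product. Catalyst intermediate D then stands at 2.20 %. After the long wait the flask gives 64.7 % of product.

    catalyst intermediate D ⇌ free catalyst + product (K = 0.0353 M, k = 67.8 h⁻¹)
    catalyst intermediate C ⇌ released group + catalyst intermediate D (K = 0.184 M, k = 62.0 h⁻¹)
    starting material + catalyst intermediate A ⇌ catalyst intermediate B (K = 353 M⁻¹, k = 296 M⁻¹ h⁻¹)
    coupling partner + free catalyst → catalyst intermediate A (k = 14.2 M⁻¹ h⁻¹)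
    catalyst intermediate B → catalyst intermediate C (k = 8.47 h⁻¹)
    coupling partner → decomposed reagent (k = 0.149 h⁻¹)

In this flask, coupling partner passed both into decomposed reagent and into catalyst intermediate A, the first 6.3 times as fast at 3.07 h. By 100 h this flask holds 0 % of its charge of coupling partner, in effect the limiting reagent, beside 31.9 % starting material. Dividing this flask's 54.4 % by our share gives 63.7 % of product, against 64.7 % after the long wait; the fade's 14.7 % of coupling partner at 10 h compares with 18 % of its charge. In a neighbour flask with 0.85 M of coupling partner, the same fade again leaves 14.7 % of its charge at 10 h; that neighbour flask holds 19.0 % of its charge, with 70.3 % product.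

The readings were computed for an exercise; noise was put on by code.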